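Daucane numbering is used (C1 methyl-bearing fusion carbon, C4 isopropyl carbinol, C5 fusion CH, C6 anisoate carbon, C8=C9 alkene, C10 angelate carbon). Everything rests on disconnecting C4–C5 in the five-membered ring, exploiting the tertiary carbinol C4 that sits beside fusion carbon C5 and oxygenated C6. An intramolecular Nozaki–Hiyama–Kishi addition of a C5 alkenylchromium to the C4 isopropyl ketone closes this ring, sets C4 and leaves the C5=C6 alkene that later supplies the C5 hydrogen and C6 oxygen. Its precursor is a cycloheptenyl triflate (C5 triflate, C5=C6) carrying a C10 silyl ether and, on quaternary C1, methyl and the 4-methyl-3-oxopentyl chain.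

Key step: step 7

Remark: α and β denote the faces of the ring system, β being the face of the C1 methyl; the C10 silyl ether is treated as sacrificial, because hydride reduction of a C10 ketone is assumed to occur anti to that methyl, so the C10 configuration of the target is installed by inversion in step 18.

Step 1
Reactants: 1 cycloheptane-1,3-dione
Product: 2 2-methylcycloheptane-1,3-dione
Conditions: MeI, K2CO3, acetone, 56 °C
Reagents that add atoms: iodomethane, CI
Why: Enolate C-alkylation: carbonate removes the doubly activated proton between the carbonyls and the soft enolate carbon is methylated, the seven-membered 1,3-dione being largely in the diketo form so that C-alkylation should prevail over O-alkylation.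

Step 2
Reactants: 2 2-methylcycloheptane-1,3-dione; 3 N-methoxy-N-methylacrylamide
Product: 4 N-methoxy-N-methyl-3-(1-methyl-2,7-dioxocycloheptyl)propanamide
Conditions: DBU (0.2 equiv), MeCN, 50 °C
Reagents that add atoms: none
Why: Michael addition: the enolate of the 2-methyl-1,3-dione adds to the β-carbon of the acrylamide, which builds quaternary C1 and brings in C2, C3 and C4 at the amide oxidation level; the product has a mirror plane, so no stereocentre is set yet.

Step 3
Reactants: 4 N-methoxy-N-methyl-3-(1-methyl-2,7-dioxocycloheptyl)propanamide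
Product: 5 N-methoxy-N-methyl-3-[(1R,2R)-2-hydroxy-1-methyl-7-oxocycloheptyl]propanamide (hydroxyl trans to the ring methyl)
Conditions: ketoreductase ((R)-selective, chosen from a commercial panel), NADP+ (cat.), i-PrOH, phosphate buffer pH 7, 30 °C
Reagents that add atoms: none
Why: Enzymatic desymmetrising ketone reduction: the enzyme reduces one of the two enantiotopic ring carbonyls from one face, which sets C10 (R) and with it C1 (R) in one event, as is established for 2,2-disubstituted cycloalkane-1,3-diones; the amide is not a substrate.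

Step 4
Reactants: 5 N-methoxy-N-methyl-3-[(1R,2R)-2-hydroxy-1-methyl-7-oxocycloheptyl]propanamide
Product: 6 3-[(1R,2R)-2-(tert-butyldimethylsilyloxy)-1-methyl-7-oxocycloheptyl]-N-methoxy-N-methylpropanamide
Conditions: TBSOTf, 2,6-lutidine, CH2Cl2, −78 → 0 °C
Reagents that add atoms: tert-butyldimethylsilyl trifluoromethanesulfonate, CC(C)(C)[Si](C)(C)OS(=O)(=O)C(F)(F)F
Why: Silyl ether formation with the silyl triflate, needed because the carbinol is next to a quaternary carbon; the ether blocks retro-aldol opening of the β-hydroxy ketone under the basic conditions of step 5.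

Step 5
Reactants: 6 3-[(1R,2R)-2-(tert-butyldimethylsilyloxy)-1-methyl-7-oxocycloheptyl]-N-methoxy-N-methylpropanamide
Product: 8 3-[(1R,7R)-7-(tert-butyldimethylsilyloxy)-1-methyl-2-(trifluoromethylsulfonyloxy)cyclohept-2-en-1-yl]-N-methoxy-N-methylpropanamide, via potassium enolate 7 (not isolated)
Conditions: KN(SiMe3)2, THF, −78 °C; then PhNTf2, −78 → 0 °C
Reagents that add atoms: N-phenylbis(trifluoromethanesulfonimide), FC(F)(F)S(=O)(=O)N(c1ccccc1)S(=O)(=O)C(F)(F)F; potassium bis(trimethylsilyl)amide (potassium of intermediate 7), C[Si](C)(C)[N-][Si](C)(C)C.[K+]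
Why: Enol triflate formation by O-sulfonylation of a ketone enolate: the C5 ketone can lose a proton only at C6 because C1 is quaternary, so a single enolate forms and is trapped on oxygen, while the far less acidic amide α-protons are left alone by one equivalent of base at −78 °C.

Step 6
Reactants: 8 3-[(1R,7R)-7-(tert-butyldimethylsilyloxy)-1-methyl-2-(trifluoromethylsulfonyloxy)cyclohept-2-en-1-yl]-N-methoxy-N-methylpropanamide; 9 isopropylmagnesium chloride
Product: 10 5-[(1R,7R)-7-(tert-butyldimethylsilyloxy)-1-methyl-2-(trifluoromethylsulfonyloxy)cyclohept-2-en-1-yl]-2-methylpentan-3-one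
Conditions: i-PrMgCl, THF, −20 → 0 °C; then aq NH4Cl
Reagents that add atoms: none
Why: Weinreb ketone synthesis: the Grignard reagent adds once to the N-methoxy-N-methylamide to give a stable magnesium chelate that releases the isopropyl ketone only on work-up, and an enol triflate does not react with a Grignard reagent when no transition metal is present.

Step 7
Reactants: 10 5-[(1R,7R)-7-(tert-butyldimethylsilyloxy)-1-methyl-2-(trifluoromethylsulfonyloxy)cyclohept-2-en-1-yl]-2-methylpentan-3-one
Product: 12 (3R,8R,8aS)-8-(tert-butyldimethylsilyloxy)-8a-methyl-3-(propan-2-yl)-1,2,3,5,6,7,8,8a-octahydroazulen-3-ol (4β-hydroxy 4α-isopropyl C5=C6 alkene in daucane terms), via alkenylchromium dichloride 11 (not isolated)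
Conditions: CrCl2 (5 equiv), NiCl2 (5 mol %), DMF, 25 → 50 °C; then H2O
Reagents that add atoms: chromium dichloride (chromium of intermediate 11), Cl[Cr]Cl
Why: Nozaki–Hiyama–Kishi reaction run intramolecularly on a ketone: nickel, reduced by CrCl2 to the zerovalent state, inserts into the C5–O bond of the enol triflate and passes the alkenyl group to chromium, and the alkenylchromium 11 (trivalent chromium) adds to the C4 carbonyl through a four-centre, oxygen-bound transition state. The closest known reaction type is the CrCl2/NiCl2 coupling of alkenyl triflates with aldehydes, which also reaches ketones when the addition is intramolecular. Ring A (the cyclopentane C1–C2–C3–C4–C5) closes in the 5-exo-trig mode, the carbonyl oxygen ending outside the ring. The new stereocentre C4 is controlled by quaternary C1: C10 is tied back toward C6 by the seven-membered ring, whereas the C1 methyl stands over the β face of the forming ring, so the isopropyl group should take the α side and leave the chromium-bound oxygen cis to the methyl. The step needs C–C bond formation to win over enolisation of the isopropyl ketone and over loss of the silyl ether, which the non-basic, carbonyl-selective organochromium secures, and the alkene position is fixed because the triflate could only form toward C6.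

Step 8
Reactants: 12 (3R,8R,8aS)-8-(tert-butyldimethylsilyloxy)-8a-methyl-3-(propan-2-yl)-1,2,3,5,6,7,8,8a-octahydroazulen-3-ol
Product: 14 cis-fused 4β,6β-diol with 5β-H and 10α-silyloxy group, via C6 alkylborane 13 (not isolated)
Conditions: BH3·THF, THF, 0 → 25 °C; then NaOH, H2O2
Reagents that add atoms: borane–tetrahydrofuran (boron of intermediate 13), [BH3-][O+]1CCCC1; hydrogen peroxide, OO
Why: Hydroboration–oxidation: boron adds to the less substituted alkene carbon C6 and hydrogen to C5 in a syn fashion, expected from the β face (the hydroxyl side, the α face carrying the isopropyl group and the C10 flank of the seven-membered ring); the facial outcome is not critical because C5 is re-set in step 10 and C6 in step 11.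

Step 9
Reactants: 14 cis-fused 4β,6β-diol
Product: 15 cis-fused 4β-hydroxy-6-ketone (5β-H)
Conditions: Dess–Martin periodinane, NaHCO3, CH2Cl2, 0 → 25 °C
Reagents that add atoms: none
Why: Dess–Martin oxidation of the secondary C6 alcohol; the tertiary C4 hydroxyl cannot be oxidised and the bicarbonate buffer protects the β-hydroxy ketone from acid-induced dehydration.

Step 10
Reactants: 15 cis-fused 4β-hydroxy-6-ketone
Product: 16 trans-fused 4β-hydroxy-6-ketone (5α-H)
Conditions: DBU (0.3 equiv), toluene, 25 °C
Reagents that add atoms: none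
Why: Base-catalysed epimerisation through the enol: C5 is the only enolisable stereocentre, and equilibration should favour the trans-fused ketone, in which C6 is trans to the bulky isopropyl group on neighbouring C4 and the C4 hydroxyl can hydrogen-bond to the C6 carbonyl; a catalytic amine base in an aprotic solvent keeps retro-aldol cleavage of C4–C5 to a minimum.

Step 11
Reactants: 16 trans-fused 4β-hydroxy-6-ketone
Product: 17 trans-fused 4β,6α-diol (5α-H, 10α-silyloxy)
Conditions: Me4NBH(OAc)3, AcOH/MeCN, −20 °C
Reagents that add atoms: none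
Why: Hydroxyl-directed reduction of the Evans–Saksena type: the C4 hydroxyl exchanges onto boron and delivers hydride intramolecularly to the β face of the C6 carbonyl, which gives the 1,3-anti diol, that is the 6α-alcohol (S at C6).

Step 12
Reactants: 17 trans-fused 4β,6α-diol; 18 4-methoxybenzoyl chloride
Product: 19 6α-(4-methoxybenzoyloxy) 10α-silyl ether with free 4β-hydroxyl
Conditions: DMAP, Et3N, CH2Cl2, 25 °C
Reagents that add atoms: none
Why: DMAP-catalysed acylation: the secondary C6 hydroxyl is esterified while the tertiary C4 hydroxyl is too hindered to react, so the anisoate of the target is installed and also protects C6 for the rest of the route.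

Step 13
Reactants: 19 6α-(4-methoxybenzoyloxy) 10α-silyl ether
Product: 20 6α-(4-methoxybenzoyloxy)-4β,10α-diol
Conditions: Bu4NF, AcOH, THF, 25 → 45 °C
Reagents that add atoms: none
Why: Fluoride-mediated desilylation; buffering with acetic acid suppresses migration or loss of the anisoate.

Step 14
Reactants: 20 6α-(4-methoxybenzoyloxy)-4β,10α-diol
Product: 22 C8=C9 enone with C10 ketone and 6α-anisoate, via C10 ketone 21 (not isolated)
Conditions: IBX (2.5 equiv), DMSO/toluene, 70 °C
Reagents that add atoms: none
Why: IBX oxidation of the secondary alcohol followed in the same pot by IBX dehydrogenation of the ketone: ketone 21 can enolise only toward C9 because C1 is quaternary, so the C8=C9 enone should form as a single regioisomer, and the tertiary alcohol and the ester are inert.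

Step 15
Reactants: 22 C8=C9 enone
Product: 23 8-methyl C10 ketone (drawn as the 8β-methyl epimer)
Conditions: Me2CuLi (from MeLi, CuI), Et2O, −78 → −30 °C; then aq NH4Cl
Reagents that add atoms: lithium dimethylcuprate, [Li+].C[Cu-]C
Why: Conjugate addition of a Gilman cuprate places the methyl group on C8; the first equivalent is consumed by the tertiary hydroxyl, cuprates do not attack benzoate esters at low temperature, and the C8 configuration (attack expected anti to the C6 ester) is irrelevant because C8 becomes trigonal in step 16.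

Step 16
Reactants: 23 8-methyl C10 ketone
Product: 24 8-methyl C8=C9 enone with C10 ketone
Conditions: IBX (1.5 equiv), DMSO, 75 °C
Reagents that add atoms: none
Why: IBX dehydrogenation of a ketone: enolisation is again possible only toward C9, so the C8=C9 double bond returns, now carrying the methyl group.

Step 17
Reactants: 24 8-methyl C8=C9 enone
Product: 25 10β-allylic alcohol (hydroxyl cis to the C1 methyl)
Conditions: NaBH4, CeCl3·7H2O, MeOH, −78 → −20 °C
Reagents that add atoms: none
Why: Luche reduction: the enone is reduced 1,2 and hydride should approach C10 from the α face, anti to the axial methyl on the neighbouring quaternary C1 (the usual sense for ketones next to an angular methyl in fused rings), which gives the 10β-alcohol, the epimer of the configuration needed.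

Step 18
Reactants: 25 10β-allylic alcohol; 26 angelic acid
Product: 27 CNP0168729.1, (3R,3aS,4S,8R,8aS)-3-hydroxy-6,8a-dimethyl-8-{[(2Z)-2-methylbut-2-enoyl]oxy}-3-(propan-2-yl)-1,2,3,3a,4,5,8,8a-octahydroazulen-4-yl 4-methoxybenzoate
Conditions: PPh3, DIAD, toluene, 0 → 25 °C
Reagents that add atoms: none
Why: Mitsunobu esterification: the 10β-alcohol is activated as its oxyphosphonium ion and displaced with inversion by angelate from the α face, anti to the C1 methyl, which gives the 10α (R) ester; the neutral conditions should preserve the Z geometry of the acid, and the tertiary C4 hydroxyl is not activated.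

Compound list

1 | cycloheptane-1,3-dione | O=C1CCCCC(=O)C1 | starting material
2 | 2-methylcycloheptane-1,3-dione | CC1C(=O)CCCCC1=O | intermediate
3 | N-methoxy-N-methylacrylamide | C=CC(=O)N(C)OC | starting material
4 | N-methoxy-N-methyl-3-(1-methyl-2,7-dioxocycloheptyl)propanamide | CON(C)C(=O)CCC1(C)C(=O)CCCCC1=O | intermediate
5 | N-methoxy-N-methyl-3-[(1R,2R)-2-hydroxy-1-methyl-7-oxocycloheptyl]propanamide | O[C@@H]1CCCCC(=O)[C@]1(C)CCC(=O)N(C)OC | intermediate
6 | 3-[(1R,2R)-2-(tert-butyldimethylsilyloxy)-1-methyl-7-oxocycloheptyl]-N-methoxy-N-methylpropanamide | CC(C)(C)[Si](C)(C)O[C@@H]1CCCCC(=O)[C@]1(C)CCC(=O)N(C)OC | intermediate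
7 | potassium enolate of 6 (C5–C6 enolate) | CC(C)(C)[Si](C)(C)O[C@@H]1CCCC=C([O-])[C@]1(C)CCC(=O)N(C)OC.[K+] | intermediate (not isolated)
8 | 3-[(1R,7R)-7-(tert-butyldimethylsilyloxy)-1-methyl-2-(trifluoromethylsulfonyloxy)cyclohept-2-en-1-yl]-N-methoxy-N-methylpropanamide | CC(C)(C)[Si](C)(C)O[C@@H]1CCCC=C(OS(=O)(=O)C(F)(F)F)[C@]1(C)CCC(=O)N(C)OC | intermediate
9 | isopropylmagnesium chloride | CC(C)[Mg]Cl | starting material
10 | 5-[(1R,7R)-7-(tert-butyldimethylsilyloxy)-1-methyl-2-(trifluoromethylsulfonyloxy)cyclohept-2-en-1-yl]-2-methylpentan-3-one (key-step precursor) | CC(C)(C)[Si](C)(C)O[C@@H]1CCCC=C(OS(=O)(=O)C(F)(F)F)[C@]1(C)CCC(=O)C(C)C | intermediate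
11 | C5 alkenylchromium dichloride (trivalent chromium) | CC(C)(C)[Si](C)(C)O[C@@H]1CCCC=C([Cr](Cl)Cl)[C@]1(C)CCC(=O)C(C)C | intermediate (not isolated)
12 | (3R,8R,8aS)-8-(tert-butyldimethylsilyloxy)-8a-methyl-3-(propan-2-yl)-1,2,3,5,6,7,8,8a-octahydroazulen-3-ol (key-step product) | CC(C)(C)[Si](C)(C)O[C@@H]1CCCC=C2[C@]1(C)CC[C@@]2(O)C(C)C | intermediate
13 | C6 alkylborane (6β-boryl, 5β-H, drawn as the monoalkylborane) | CC(C)(C)[Si](C)(C)O[C@@H]1CCC[C@@H](B)[C@H]2[C@]1(C)CC[C@@]2(O)C(C)C | intermediate (not isolated)
14 | cis-fused 4β,6β-diol (5β-H, 4α-isopropyl, 1β-methyl, 10α-silyloxy) | CC(C)(C)[Si](C)(C)O[C@@H]1CCC[C@@H](O)[C@H]2[C@]1(C)CC[C@@]2(O)C(C)C | intermediate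
15 | cis-fused 4β-hydroxy-6-ketone (5β-H) | CC(C)(C)[Si](C)(C)O[C@@H]1CCCC(=O)[C@H]2[C@]1(C)CC[C@@]2(O)C(C)C | intermediate
16 | trans-fused 4β-hydroxy-6-ketone (5α-H) | CC(C)(C)[Si](C)(C)O[C@@H]1CCCC(=O)[C@@H]2[C@]1(C)CC[C@@]2(O)C(C)C | intermediate
17 | trans-fused 4β,6α-diol (5α-H, 10α-silyloxy) | CC(C)(C)[Si](C)(C)O[C@@H]1CCC[C@H](O)[C@@H]2[C@]1(C)CC[C@@]2(O)C(C)C | intermediate
18 | 4-methoxybenzoyl chloride | COc1ccc(cc1)C(Cl)=O | starting material
19 | 6α-(4-methoxybenzoyloxy) 10α-silyl ether with free 4β-hydroxyl | CC(C)(C)[Si](C)(C)O[C@@H]1CCC[C@H](OC(=O)c3ccc(OC)cc3)[C@@H]2[C@]1(C)CC[C@@]2(O)C(C)C | intermediate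
20 | 6α-(4-methoxybenzoyloxy)-4β,10α-diol | O[C@@H]1CCC[C@H](OC(=O)c3ccc(OC)cc3)[C@@H]2[C@]1(C)CC[C@@]2(O)C(C)C | intermediate
21 | C10 ketone with 6α-anisoate and 4β-hydroxyl | O=C1CCC[C@H](OC(=O)c3ccc(OC)cc3)[C@@H]2[C@]1(C)CC[C@@]2(O)C(C)C | intermediate (not isolated)
22 | C8=C9 enone (C10 ketone, 6α-anisoate, 4β-hydroxyl) | O=C1C=CC[C@H](OC(=O)c3ccc(OC)cc3)[C@@H]2[C@]1(C)CC[C@@]2(O)C(C)C | intermediate
23 | 8β-methyl C10 ketone (the 8α epimer is equally usable) | O=C1C[C@@H](C)C[C@H](OC(=O)c3ccc(OC)cc3)[C@@H]2[C@]1(C)CC[C@@]2(O)C(C)C | intermediate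
24 | 8-methyl C8=C9 enone (C10 ketone) | O=C1C=C(C)C[C@H](OC(=O)c3ccc(OC)cc3)[C@@H]2[C@]1(C)CC[C@@]2(O)C(C)C | intermediate
25 | 10β-allylic alcohol (6α-anisoate, 4β-hydroxyl) | O[C@H]1C=C(C)C[C@H](OC(=O)c3ccc(OC)cc3)[C@@H]2[C@]1(C)CC[C@@]2(O)C(C)C | intermediate
26 | angelic acid, (Z)-2-methylbut-2-enoic acid | C/C=C(/C)C(O)=O | starting material
27 | CNP0168729.1, (3R,3aS,4S,8R,8aS)-3-hydroxy-6,8a-dimethyl-8-{[(2Z)-2-methylbut-2-enoyl]oxy}-3-(propan-2-yl)-1,2,3,3a,4,5,8,8a-octahydroazulen-4-yl 4-methoxybenzoate | C/C=C(/C)C(=O)O[C@@H]1C=C(C)C[C@H](OC(=O)c2ccc(OC)cc2)[C@@H]2[C@]1(C)CC[C@@]2(O)C(C)C | target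

Total step count: 18. Longest linear sequence: 18 steps, from cycloheptane-1,3-dione 1.

Steps most likely to fail

Step 7: the ring closure may show poor facial selectivity at C4, or the alkenylchromium may be protonated before it adds to the hindered, enolisable ketone. The fallback closes the ring at the aldehyde oxidation level and brings in the isopropyl group afterwards. It sets out from 8: reduction of the Weinreb amide with i-Bu2AlH at −78 °C should give the aldehyde F1; CrCl2 with catalytic NiCl2 in DMF should close the ring onto the far more reactive aldehyde to give the secondary allylic alcohol F2 as a mixture of C4 epimers; Dess–Martin oxidation should give the enone F3; 1,2-addition of i-PrMgCl (9) with CeCl3 at −78 °C, expected from the α face anti to the C1 methyl, comes back to the route at 12.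

Step 18: displacement at a carbinol next to a quaternary carbon may be slow, and elimination to a diene or Z-to-E isomerisation of the acid may intervene. The fallback separates inversion from acylation. It sets out from 25: Mitsunobu reaction with the more acidic chloroacetic acid (PPh3, DIAD) should give the 10α-chloroacetate F4; thiourea with NaHCO3 in ethanol should remove the chloroacetyl group without touching the anisoate to give the 10α-alcohol F5; Yamaguchi esterification with the mixed anhydride made from angelic acid 26 and 2,4,6-trichlorobenzoyl chloride (Et3N, toluene, 80 °C) comes back to the route at 27.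

Step 10: retro-aldol opening of the C4–C5 bond or dehydration of the β-hydroxy ketone may compete with epimerisation at C5. The fallback masks the hydroxyl before equilibration. It sets out from 15: silylation with N-(trimethylsilyl)imidazole should give the C4 trimethylsilyl ether F6, which cannot fragment; DBU in toluene at 60 °C should equilibrate C5 to the trans-fused silyl ether F7; PPTS in methanol at 0 °C should remove the trimethylsilyl group while the C10 silyl ether stays, which comes back to the route at 16.

Further compounds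

F1 | step 7 | 3-[(1R,7R)-7-(tert-butyldimethylsilyloxy)-1-methyl-2-(trifluoromethylsulfonyloxy)cyclohept-2-en-1-yl]propanal | CC(C)(C)[Si](C)(C)O[C@@H]1CCCC=C(OS(=O)(=O)C(F)(F)F)[C@]1(C)CCC=O
F2 | step 7 | bicyclic secondary allylic alcohol (C4 carbinol without isopropyl, both C4 epimers, C5=C6 alkene, 10α-silyloxy) | CC(C)(C)[Si](C)(C)O[C@@H]1CCCC=C2[C@]1(C)CCC2O
F3 | step 7 | bicyclic enone (C4 ketone conjugated to C5=C6, 10α-silyloxy) | CC(C)(C)[Si](C)(C)O[C@@H]1CCCC=C2[C@]1(C)CCC2=O
F4 | step 18 | 10α-chloroacetate (6α-anisoate, 4β-hydroxyl) | ClCC(=O)O[C@@H]1C=C(C)C[C@H](OC(=O)c3ccc(OC)cc3)[C@@H]2[C@]1(C)CC[C@@]2(O)C(C)C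
F5 | step 18 | 10α-allylic alcohol (6α-anisoate, 4β-hydroxyl) | O[C@@H]1C=C(C)C[C@H](OC(=O)c3ccc(OC)cc3)[C@@H]2[C@]1(C)CC[C@@]2(O)C(C)C
F6 | step 10 | cis-fused 6-ketone with C4 trimethylsilyl ether (5β-H) | CC(C)(C)[Si](C)(C)O[C@@H]1CCCC(=O)[C@H]2[C@]1(C)CC[C@@]2(O[Si](C)(C)C)C(C)C
F7 | step 10 | trans-fused 6-ketone with C4 trimethylsilyl ether (5α-H) | CC(C)(C)[Si](C)(C)O[C@@H]1CCCC(=O)[C@@H]2[C@]1(C)CC[C@@]2(O[Si](C)(C)C)C(C)C
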